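**Retrosynthetic overview**
1. Target 13 ⇐ 11 by one hydrogenolysis that removes two benzyl ethers and cuts the benzylic C–O bond of a flavanone ring, which unmasks the dihydrochalcone chain; O5 stays benzylated until then, so the lactone can only sit on the oxygen ortho to the ketone.
2. 11 ⇐ lactol 10 by oxidation.
3. 10 ⇐ chalcone 6 + cinnamaldehyde 7 in one amine-catalysed cascade: C4–C4a bond (sets 4R), lactol C–O bond and flavanone C–O bond.
4. 6 ⇐ ketone 3 + aldehyde 4 (Claisen–Schmidt); 3 ⇐ 1 by para-selective benzylation.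
5. Ring order: all arenes are bought; the lactol ring (later the lactone) and the flavanone ring close together in step 3; the flavanone ring is reopened in step 5.

Assumption: C4 is R as read from the SMILES (ring aryl > phenyl > CH2 > H); the lactol and flavanone centres made on the way are uncontrolled and both are erased later, so 10, 11 and 12 are epimer mixtures with one configuration at C4.

**Step 1**
Reactants: 1 1-(2,4,6-trihydroxyphenyl)ethan-1-one; 2 benzyl bromide
Product: 3 1-[4-(benzyloxy)-2,6-dihydroxyphenyl]ethan-1-one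
Conditions: BnBr (1.0 equiv), K2CO3 (1.0 equiv), DMF, 0 °C → rt
Reagents that add atoms: benzyl bromide, BrCc1ccccc1
Why: Williamson etherification with one equivalent of mild base goes to the 4-OH, the most acidic hydroxyl and the only one neither chelated to nor flanking the acetyl group, so both ortho hydroxyls stay free (no stereocenter).

**Step 2**
Reactants: 3 1-[4-(benzyloxy)-2,6-dihydroxyphenyl]ethan-1-one; 4 4-(benzyloxy)benzaldehyde
Product: 6 (E)-1-[4-(benzyloxy)-2,6-dihydroxyphenyl]-3-[4-(benzyloxy)phenyl]prop-2-en-1-one, via aldol adduct 5 (not isolated)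
Conditions: KOH (50% aq), EtOH, rt, 48 h; then 1 M HCl, 0 °C
Reagents that add atoms: none
Why: Claisen–Schmidt aldol condensation in which the methyl ketone enolate adds to the non-enolisable aldehyde and aldol 5 loses water by E1cB to the (E)-enone, the polyphenoxide keeping the product ring-open until cold acidification (no stereocenter kept).

**Step 3**
Reactants: 6 (E)-1-[4-(benzyloxy)-2,6-dihydroxyphenyl]-3-[4-(benzyloxy)phenyl]prop-2-en-1-one; 7 (E)-3-phenylprop-2-enal
Product: 10 (4R)-5-(benzyloxy)-8-[4-(benzyloxy)phenyl]-2-hydroxy-4-phenyl-3,4,8,9-tetrahydro-2H,10H-pyrano[2,3-f]chromen-10-one, via open-chain aldehyde 8 (not isolated), via chalcone lactol 9 (not isolated)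
Conditions: 7 (1.2 equiv), (R)-2-[diphenyl(trimethylsilyloxy)methyl]pyrrolidine (20 mol %), PhCO2H (20 mol %), toluene, 0 °C → rt; then Et3N (0.5 equiv), rt
Reagents that add atoms: none
Why: Proposed new method: the (R)-prolinol silyl ether turns 7 into its (E)-iminium ion, whose Si face at the β-carbon is shielded by the diphenyl(silyloxy)methyl group, so C3' of the symmetric, vinylogous-acid-like ring A of 6 adds to the Re face in a Friedel–Crafts-type Michael addition and sets C4 as R, the released aldehyde 8 is trapped by the neighbouring 2'-OH as lactol 9 (first ring), and Et3N then drives 6-endo oxa-Michael closure of the remaining 6'-OH onto the enone (second ring, the flavanone), which also blocks a second annulation; the closest known reactions are the diarylprolinol silyl ether catalysed Friedel–Crafts alkylation/hemiacetalisation of naphthols, sesamol and 4-hydroxycoumarin with enals and the base-mediated chalcone–flavanone isomerisation.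

**Step 4**
Reactants: 10 (4R)-5-(benzyloxy)-8-[4-(benzyloxy)phenyl]-2-hydroxy-4-phenyl-3,4,8,9-tetrahydro-2H,10H-pyrano[2,3-f]chromen-10-one
Product: 11 (4R)-5-(benzyloxy)-8-[4-(benzyloxy)phenyl]-4-phenyl-3,4,8,9-tetrahydro-2H,10H-pyrano[2,3-f]chromene-2,10-dione
Conditions: TEMPO (20 mol %), PhI(OAc)2 (1.5 equiv), CH2Cl2, rt
Reagents that add atoms: none
Why: Oxoammonium (TEMPO/PhI(OAc)2) oxidation of a lactol to the lactone, clean here because 10 has no free phenol; C4 is not enolisable and stays R, and the lactol carbon stops being a stereocenter.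

**Step 5**
Reactants: 11 (4R)-5-(benzyloxy)-8-[4-(benzyloxy)phenyl]-4-phenyl-3,4,8,9-tetrahydro-2H,10H-pyrano[2,3-f]chromene-2,10-dione
Product: 13 (4R)-5,7-dihydroxy-8-[3-(4-hydroxyphenyl)propanoyl]-4-phenyl-3,4-dihydro-2H-chromen-2-one, via debenzylated flavanone lactone 12 (not isolated)
Conditions: H2 (1 atm), Pd/C (10 wt %), EtOAc–AcOH (10:1), rt
Reagents that add atoms: none
Why: Pd-catalysed hydrogenolysis cleaves the two benzyl aryl ethers and then the flavanone C–O bond of 12, a secondary benzylic aryl ether activated by the freed para-hydroxyl (the classical flavanone to dihydrochalcone opening), which erases the uncontrolled flavanone centre, while the chelated aryl ketone, the lactone (it cannot migrate to the freed 5-OH in this non-nucleophilic medium) and the C4 centre are untouched.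

**Compound list**
1 | 1-(2,4,6-trihydroxyphenyl)ethan-1-one (2,4,6-trihydroxyacetophenone) | CC(=O)c1c(O)cc(O)cc1O | starting material
2 | benzyl bromide | BrCc1ccccc1 | starting material
3 | 1-[4-(benzyloxy)-2,6-dihydroxyphenyl]ethan-1-one | CC(=O)c1c(O)cc(OCc2ccccc2)cc1O | intermediate
4 | 4-(benzyloxy)benzaldehyde | O=Cc1ccc(OCc2ccccc2)cc1 | starting material
5 | 1-[4-(benzyloxy)-2,6-dihydroxyphenyl]-3-[4-(benzyloxy)phenyl]-3-hydroxypropan-1-one (racemic aldol adduct) | O=C(CC(O)c1ccc(OCc2ccccc2)cc1)c1c(O)cc(OCc2ccccc2)cc1O | intermediate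
6 | (E)-1-[4-(benzyloxy)-2,6-dihydroxyphenyl]-3-[4-(benzyloxy)phenyl]prop-2-en-1-one (chalcone) | O=C(/C=C/c1ccc(OCc2ccccc2)cc1)c1c(O)cc(OCc2ccccc2)cc1O | intermediate
7 | (E)-3-phenylprop-2-enal (cinnamaldehyde) | O=C/C=C/c1ccccc1 | starting material
8 | (3R)-3-{6-(benzyloxy)-3-[(E)-3-(4-(benzyloxy)phenyl)prop-2-enoyl]-2,4-dihydroxyphenyl}-3-phenylpropanal | O=CC[C@H](c1ccccc1)c1c(OCc2ccccc2)cc(O)c(C(=O)/C=C/c2ccc(OCc3ccccc3)cc2)c1O | intermediate
9 | (4R)-5-(benzyloxy)-8-[(E)-3-(4-(benzyloxy)phenyl)prop-2-enoyl]-4-phenylchromane-2,7-diol (both C2 epimers) | OC1C[C@H](c2ccccc2)c2c(OCc3ccccc3)cc(O)c(C(=O)/C=C/c3ccc(OCc4ccccc4)cc3)c2O1 | intermediate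
10 | (4R)-5-(benzyloxy)-8-[4-(benzyloxy)phenyl]-2-hydroxy-4-phenyl-3,4,8,9-tetrahydro-2H,10H-pyrano[2,3-f]chromen-10-one (epimers at C2 and C8) | OC1C[C@H](c2ccccc2)c2c(OCc3ccccc3)cc3OC(c4ccc(OCc5ccccc5)cc4)CC(=O)c3c2O1 | intermediate
11 | (4R)-5-(benzyloxy)-8-[4-(benzyloxy)phenyl]-4-phenyl-3,4,8,9-tetrahydro-2H,10H-pyrano[2,3-f]chromene-2,10-dione (both C8 epimers) | O=C1C[C@H](c2ccccc2)c2c(OCc3ccccc3)cc3OC(c4ccc(OCc5ccccc5)cc4)CC(=O)c3c2O1 | intermediate
12 | (4R)-5-hydroxy-8-(4-hydroxyphenyl)-4-phenyl-3,4,8,9-tetrahydro-2H,10H-pyrano[2,3-f]chromene-2,10-dione (both C8 epimers) | O=C1C[C@H](c2ccccc2)c2c(O)cc3OC(c4ccc(O)cc4)CC(=O)c3c2O1 | intermediate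
13 | (4R)-5,7-dihydroxy-8-[3-(4-hydroxyphenyl)propanoyl]-4-phenyl-3,4-dihydro-2H-chromen-2-one (CNP0246155.1) | O=C1C[C@H](c2ccccc2)c2c(O)cc(O)c(C(=O)CCc3ccc(O)cc3)c2O1 | target

**Totals**
Total step count: 5. Longest linear sequence: 5 steps (1 → 3 → 6 → 10 → 11 → 13).

**Steps most likely to fail**

Step 3. The ketone-deactivated ring A may be too weak a nucleophile. Other failure modes are 1,2-addition leading to a 2-phenylchromene, a second annulation, and attack at the flavanone C8 if ring closure comes first. The fallback sets the stereocentre by aryl transfer to a preformed coumarin instead of arene addition to an enal. It sets out from 6: ethyl propiolate with Pd(OAc)2 in TFA/CH2Cl2 at rt brings about hydroarylation–lactonisation at the carbon ortho to a free hydroxyl, and the acid closes the flavanone. This gives 5-(benzyloxy)-8-[4-(benzyloxy)phenyl]-8,9-dihydro-2H,10H-pyrano[2,3-f]chromene-2,10-dione F3. PhB(OH)2 with Rh(acac)(C2H4)2 and (R)-SEGPHOS in dioxane–H2O at 60 °C then adds phenyl to C4 of the coumarin, and the route is rejoined at 11.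

Step 5. The ring C–O bond may cleave slowly, or the ketone may be over-reduced. The fallback removes the need for any flavanone opening and sets out from 6.
- The enone C=C is hydrogenated first (H2, Pd/C poisoned with Ph2S, EtOAc, rt; benzyl ethers survive) to 1-[4-(benzyloxy)-2,6-dihydroxyphenyl]-3-[4-(benzyloxy)phenyl]propan-1-one F4.
- The amine-catalysed Friedel–Crafts/hemiacetalisation of step 3 with 7, run on this symmetric ring, gives (4R)-5-(benzyloxy)-8-{3-[4-(benzyloxy)phenyl]propanoyl}-4-phenylchromane-2,7-diol F5.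
- Ag2CO3 on Celite in refluxing toluene oxidises the lactol beside the chelated phenol to (4R)-5-(benzyloxy)-8-{3-[4-(benzyloxy)phenyl]propanoyl}-7-hydroxy-4-phenylchroman-2-one F6.
- H2, Pd/C in EtOAc then removes only the two benzyl groups, and the route is rejoined at 13.

Step 2. The aldol condensation of a ketone with two free ortho hydroxyls is slow, and the chalcone may cyclise on work-up. The fallback takes the C6–C3–C6 unit from a natural flavanone instead of building it by aldol chemistry. It sets out from 2 and commercial racemic naringenin F1: K2CO3 (2.2 equiv) and 2 (2.1 equiv) in refluxing acetone benzylate the two non-chelated hydroxyls to 7-(benzyloxy)-2-[4-(benzyloxy)phenyl]-5-hydroxychroman-4-one F2, the ring-closed isomer of 6. F2 is put into step 3 in place of 6: the amine/Et3N medium equilibrates it with the chalcone, and in the flavanone only C6 has a free ortho hydroxyl to trap the aldehyde. The price is a C6/C8 question that the symmetric chalcone avoids. The route is rejoined at 10.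

**Further compounds**
F1 | step 2 | naringenin (racemic 5,7-dihydroxy-2-(4-hydroxyphenyl)chroman-4-one) | O=C1CC(c2ccc(O)cc2)Oc2cc(O)cc(O)c12
F2 | step 2 | 7-(benzyloxy)-2-[4-(benzyloxy)phenyl]-5-hydroxychroman-4-one (racemic) | O=C1CC(c2ccc(OCc3ccccc3)cc2)Oc2cc(OCc3ccccc3)cc(O)c12
F3 | step 3 | 5-(benzyloxy)-8-[4-(benzyloxy)phenyl]-8,9-dihydro-2H,10H-pyrano[2,3-f]chromene-2,10-dione (racemic at C8) | O=C1C=Cc2c(OCc3ccccc3)cc3OC(c4ccc(OCc5ccccc5)cc4)CC(=O)c3c2O1
F4 | step 5 | 1-[4-(benzyloxy)-2,6-dihydroxyphenyl]-3-[4-(benzyloxy)phenyl]propan-1-one | O=C(CCc1ccc(OCc2ccccc2)cc1)c1c(O)cc(OCc2ccccc2)cc1O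
F5 | step 5 | (4R)-5-(benzyloxy)-8-{3-[4-(benzyloxy)phenyl]propanoyl}-4-phenylchromane-2,7-diol (both C2 epimers) | OC1C[C@H](c2ccccc2)c2c(OCc3ccccc3)cc(O)c(C(=O)CCc3ccc(OCc4ccccc4)cc3)c2O1
F6 | step 5 | (4R)-5-(benzyloxy)-8-{3-[4-(benzyloxy)phenyl]propanoyl}-7-hydroxy-4-phenylchroman-2-one | O=C1C[C@H](c2ccccc2)c2c(OCc3ccccc3)cc(O)c(C(=O)CCc3ccc(OCc4ccccc4)cc3)c2O1
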